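**Retrosynthetic overview**
- The two C–Br bonds are made last from a cyclohexenol that carries a primary silyl ether; the side-chain C–Cl comes from SN2 inversion of an allylic alcohol, and the ring carbinol from 1,2-reduction of a cyclohexenone.
- The cyclohexenone (the only ring, formed once, in step 14) comes from ring-closing metathesis of an acyclic α-methylene ketone.
- The α-methylene ketone comes from a Stille acylation that joins an acyl chloride (fragment A, C8, carries the C–Cl stereocentre) and an α-stannyl allylic bis-silyl ether (fragment B, C4, carries the carbinol stereocentre).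
- Fragment A: isobutyronitrile + allyl bromide; organocatalytic α-chlorination of an aldehyde, then Cu-catalysed vinylation of the derived triflate.
- Fragment B: methyl glycolate + ethynyltrimethylsilane; asymmetric transfer hydrogenation of an ynone, then internal hydrostannation.

Assumption: the sense of induction in steps 3 and 9 follows the accepted catalyst models (not checked against data here); if either runs the other way, the antipodal catalyst is used.

**Fragment A**

Step 1
Reactants: 1 isobutyronitrile; 2 allyl bromide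
Product: 4 2,2-dimethylpent-4-enenitrile, via lithiated nitrile 3 (not isolated)
Conditions: LiN(iPr)2 (commercial solution), THF, −78 °C; then 2, −78 °C → rt
Reagents that add atoms: none
Why: α-Alkylation of a nitrile: the tertiary α-cyano carbanion undergoes SN2 allylation and builds the gem-dimethyl quaternary carbon (no stereocentre).

Step 2
Reactants: 4 2,2-dimethylpent-4-enenitrile
Product: 6 2,2-dimethyl-4-oxobutanenitrile, via ozonide 5 (not isolated)
Conditions: O3, CH2Cl2, −78 °C; then PPh3, −78 °C → rt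
Reagents that add atoms: ozone, [O-][O+]=O
Why: Ozonolysis with reductive work-up cleaves the terminal alkene to the aldehyde while the nitrile is inert.

Step 3
Reactants: 6 2,2-dimethyl-4-oxobutanenitrile
Product: 8 (3R)-3-chloro-4-hydroxy-2,2-dimethylbutanenitrile, via α-chloroaldehyde 7 (not isolated)
Conditions: (5R)-5-benzyl-2,2,3-trimethylimidazolidin-4-one·CF3CO2H (10 mol%), 2,3,4,5,6,6-hexachlorocyclohexa-2,4-dien-1-one (1.2 equiv), acetone, −30 °C; solvent exchange to EtOH, NaBH4, 0 °C
Reagents that add atoms: 2,3,4,5,6,6-hexachlorocyclohexa-2,4-dien-1-one, O=C1C(Cl)=C(Cl)C(Cl)=C(Cl)C1(Cl)Cl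
Why: Enamine-catalysed enantioselective α-chlorination of an aldehyde: Cl+ adds to the enamine face opposite the catalyst benzyl group to set the (R) C–Cl centre, and immediate borohydride reduction prevents racemisation.

Step 4
Reactants: 8 (3R)-3-chloro-4-hydroxy-2,2-dimethylbutanenitrile
Product: 10 (3S)-3-chloro-2,2-dimethylhex-5-enenitrile, via triflate 9 (not isolated)
Conditions: Tf2O, 2,6-lutidine, CH2Cl2, −78 °C; then cannulate into CH2=CHMgBr (4 equiv), CuI (10 mol%), THF, −78 → −20 °C
Reagents that add atoms: vinylmagnesium bromide, C=C[Mg]Br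
Why: Cu-catalysed Grignard–alkyl triflate cross-coupling (SN2 at the primary carbon); the neopentylic secondary chloride is inert, so the stereocentre is untouched (the descriptor changes to S only through priorities).

Step 5
Reactants: 10 (3S)-3-chloro-2,2-dimethylhex-5-enenitrile
Product: 12 (3S)-3-chloro-2,2-dimethylhex-5-enal, via aluminated imine 11 (not isolated)
Conditions: iBu2AlH, CH2Cl2, −78 → 0 °C; then 1 M aq. HCl, 0 °C
Reagents that add atoms: water, O
Why: Partial reduction of the hindered nitrile by iBu2AlH stops at the N-aluminated imine, which hydrolyses to the aldehyde; the α-carbon is quaternary, so nothing can epimerise or eliminate.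

Step 6
Reactants: 12 (3S)-3-chloro-2,2-dimethylhex-5-enal
Product: 13 (3S)-3-chloro-2,2-dimethylhex-5-enoic acid
Conditions: NaClO2, NaH2PO4, 2-methylbut-2-ene, tBuOH/H2O, 0 °C → rt
Reagents that add atoms: sodium chlorite, [Na+].[O-]Cl=O
Why: Pinnick oxidation converts only the aldehyde, with HOCl trapped by 2-methylbut-2-ene so that the terminal alkene survives.

**Fragment B**

Step 7
Reactants: 14 methyl glycolate
Product: 15 methyl 2-[(tert-butyldimethylsilyl)oxy]acetate
Conditions: TBSCl, imidazole, CH2Cl2, 0 °C → rt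
Reagents that add atoms: tert-butyldimethylsilyl chloride, CC(C)(C)[Si](C)(C)Cl
Why: Standard O-silylation of the primary alcohol; this oxygen later becomes the CH2Br carbon's leaving group.

Step 8
Reactants: 15 methyl 2-[(tert-butyldimethylsilyl)oxy]acetate; 16 ethynyltrimethylsilane
Product: 19 1-[(tert-butyldimethylsilyl)oxy]-4-(trimethylsilyl)but-3-yn-2-one, via lithium acetylide 17 (not isolated), via alkynyltrifluoroborate 18 (not isolated)
Conditions: 16, nBuLi, THF, −78 °C; BF3·OEt2, −78 °C; then 15, −78 °C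
Reagents that add atoms: none
Why: Yamaguchi-type ynone synthesis: the alkynyl borate adds once to the ester and the tetrahedral adduct is held by boron until work-up, so no over-addition occurs.

Step 9
Reactants: 19 1-[(tert-butyldimethylsilyl)oxy]-4-(trimethylsilyl)but-3-yn-2-one
Product: 20 (2R)-1-[(tert-butyldimethylsilyl)oxy]-4-(trimethylsilyl)but-3-yn-2-ol
Conditions: Ru[(S,S)-TsDPEN](p-cymene) (16-electron amido complex, 1 mol%), iPrOH, rt
Reagents that add atoms: none
Why: Noyori asymmetric transfer hydrogenation of an ynone: bifunctional hydride delivery distinguishes the alkynyl from the CH2OTBS side and sets the (R) carbinol under base-free conditions.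

Step 10
Reactants: 20 (2R)-1-[(tert-butyldimethylsilyl)oxy]-4-(trimethylsilyl)but-3-yn-2-ol
Product: 21 (2R)-1-[(tert-butyldimethylsilyl)oxy]-2-[(triethylsilyl)oxy]-4-(trimethylsilyl)but-3-yne
Conditions: TESCl, imidazole, CH2Cl2, 0 °C
Reagents that add atoms: chlorotriethylsilane, CC[Si](Cl)(CC)CC
Why: O-Silylation gives a secondary TES ether that can later be removed in the presence of the primary TBS ether; the stereocentre is not touched.

Step 11
Reactants: 21 (2R)-1-[(tert-butyldimethylsilyl)oxy]-2-[(triethylsilyl)oxy]-4-(trimethylsilyl)but-3-yne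
Product: 22 (2R)-1-[(tert-butyldimethylsilyl)oxy]-2-[(triethylsilyl)oxy]but-3-yne
Conditions: K2CO3 (0.2 equiv), MeOH, 0 °C
Reagents that add atoms: none
Why: Base-catalysed methanolysis cleaves only the C(sp)–Si bond; both silyl ethers survive the brief cold treatment.

Step 12
Reactants: 22 (2R)-1-[(tert-butyldimethylsilyl)oxy]-2-[(triethylsilyl)oxy]but-3-yne
Product: 23 tributyl{(3S)-4-[(tert-butyldimethylsilyl)oxy]-3-[(triethylsilyl)oxy]but-1-en-2-yl}stannane
Conditions: Bu3SnH, Mo(CO)3(CNtBu)3 (3 mol%), hydroquinone (10 mol%), THF, 55 °C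
Reagents that add atoms: tributyltin hydride, CCCC[SnH](CCCC)CCCC
Why: Mo-catalysed hydrostannation of a propargylic ether places tin on the internal carbon next to the oxygenated centre (α-stannane); the descriptor changes to S only through priorities.

**Coupling and endgame**

Step 13
Reactants: 13 (3S)-3-chloro-2,2-dimethylhex-5-enoic acid; 23 tributyl{(3S)-4-[(tert-butyldimethylsilyl)oxy]-3-[(triethylsilyl)oxy]but-1-en-2-yl}stannane
Product: 25 (2R,6S)-1-[(tert-butyldimethylsilyl)oxy]-6-chloro-5,5-dimethyl-3-methylidene-2-[(triethylsilyl)oxy]non-8-en-4-one, via acid chloride 24 (not isolated)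
Conditions: 13, (COCl)2, DMF (cat.), CH2Cl2, 0 °C → rt, evaporate; then 23, Pd2(dba)3 (2.5 mol%), P(2-furyl)3 (10 mol%), toluene, CO (1 atm), 60 °C
Reagents that add atoms: none
Why: Stille acylation: zerovalent palladium inserts into the acyl chloride, the alkenyl group transfers from tin and reductive elimination gives the enone under neutral conditions (CO suppresses decarbonylation); both stereocentres are spectators.

Step 14
Reactants: 25 (2R,6S)-1-[(tert-butyldimethylsilyl)oxy]-6-chloro-5,5-dimethyl-3-methylidene-2-[(triethylsilyl)oxy]non-8-en-4-one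
Product: 26 (5S)-2-{(1R)-2-[(tert-butyldimethylsilyl)oxy]-1-[(triethylsilyl)oxy]ethyl}-5-chloro-6,6-dimethylcyclohex-2-en-1-one
Conditions: second-generation Grubbs catalyst RuCl2(=CHPh)(H2IMes)(PCy3) (5 mol%), toluene (5 mM), 80 °C, Ar sparge
Reagents that add atoms: none
Why: Ring-closing metathesis: the Ru alkylidene loads on the allyl terminus and closes onto the 1,1-disubstituted enone alkene, helped by the gem-dimethyl group and driven by loss of ethene.

Step 15
Reactants: 26 (5S)-2-{(1R)-2-[(tert-butyldimethylsilyl)oxy]-1-[(triethylsilyl)oxy]ethyl}-5-chloro-6,6-dimethylcyclohex-2-en-1-one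
Product: 27 (1R,5S)-2-{(1R)-2-[(tert-butyldimethylsilyl)oxy]-1-[(triethylsilyl)oxy]ethyl}-5-chloro-6,6-dimethylcyclohex-2-en-1-ol
Conditions: NaBH4, CeCl3·7H2O, MeOH, −40 °C
Reagents that add atoms: none
Why: Luche 1,2-reduction: hydride is expected to enter on the ring face opposite the C5 chlorine (the other face is blocked by the pseudoaxial C6 methyl or by axial Cl in either half-chair), giving the carbinol cis to chlorine.

Step 16
Reactants: 27 (1R,5S)-2-{(1R)-2-[(tert-butyldimethylsilyl)oxy]-1-[(triethylsilyl)oxy]ethyl}-5-chloro-6,6-dimethylcyclohex-2-en-1-ol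
Product: 28 (1R,5S)-2-{(1R)-2-[(tert-butyldimethylsilyl)oxy]-1-hydroxyethyl}-5-chloro-6,6-dimethylcyclohex-2-en-1-ol
Conditions: pyridinium p-toluenesulfonate (20 mol%), MeOH/CH2Cl2, 0 °C
Reagents that add atoms: none
Why: Mild acid-catalysed methanolysis removes the more labile TES ether and leaves the primary TBS ether and the allylic alcohol intact.

Step 17
Reactants: 28 (1R,5S)-2-{(1R)-2-[(tert-butyldimethylsilyl)oxy]-1-hydroxyethyl}-5-chloro-6,6-dimethylcyclohex-2-en-1-ol
Product: 29 (1S,5S)-2-{(1S)-2-[(tert-butyldimethylsilyl)oxy]-1-chloroethyl}-5-chloro-6,6-dimethylcyclohex-2-en-1-ol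
Conditions: PPh3 (1.2 equiv), Cl3CC(O)CCl3, CH2Cl2, −20 °C
Reagents that add atoms: hexachloroacetone, O=C(C(Cl)(Cl)Cl)C(Cl)(Cl)Cl
Why: Appel-type chlorination with PPh3/hexachloroacetone: the side-chain allylic alkoxyphosphonium is displaced by chloride with SN2 inversion (1R → 1S), the neopentylic ring carbinol cannot be displaced at this temperature, and the silylated β-oxygen avoids neighbouring-group participation.

Step 18
Reactants: 29 (1S,5S)-2-{(1S)-2-[(tert-butyldimethylsilyl)oxy]-1-chloroethyl}-5-chloro-6,6-dimethylcyclohex-2-en-1-ol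
Product: 30 (4S,6R)-6-bromo-1-[(1S)-2-bromo-1-chloroethyl]-4-chloro-5,5-dimethylcyclohex-1-ene
Conditions: Ph3PBr2 (commercial, 3 equiv), 2,6-di-tert-butyl-4-methylpyridine (1.5 equiv), CH2Cl2, 0 °C → rt
Reagents that add atoms: dibromotriphenylphosphorane, BrP(Br)(c1ccccc1)(c1ccccc1)c1ccccc1
Why: Dibromophosphorane bromination: the ring alkoxyphosphonium is displaced by bromide with SN2 inversion to the (6R) bromide trans to chlorine, and the primary TBS ether is converted directly into CH2Br (silyl ether to bromide), with the hindered pyridine buffering HBr.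

**Compound list**
1 | isobutyronitrile | CC(C)C#N | starting material
2 | allyl bromide | C=CCBr | starting material
3 | 2-lithio-2-methylpropanenitrile | [Li]C(C)(C)C#N | intermediate
4 | 2,2-dimethylpent-4-enenitrile | C=CCC(C)(C)C#N | intermediate
5 | 2,2-dimethyl-3-(1,2,4-trioxolan-3-yl)propanenitrile (racemic ozonide) | N#CC(C)(C)CC1OCOO1 | intermediate
6 | 2,2-dimethyl-4-oxobutanenitrile | N#CC(C)(C)CC=O | intermediate
7 | (3R)-3-chloro-2,2-dimethyl-4-oxobutanenitrile | N#CC(C)(C)[C@@H](Cl)C=O | intermediate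
8 | (3R)-3-chloro-4-hydroxy-2,2-dimethylbutanenitrile | N#CC(C)(C)[C@@H](Cl)CO | intermediate
9 | (2R)-2-chloro-3-cyano-3-methylbutyl trifluoromethanesulfonate | N#CC(C)(C)[C@@H](Cl)COS(=O)(=O)C(F)(F)F | intermediate
10 | (3S)-3-chloro-2,2-dimethylhex-5-enenitrile | N#CC(C)(C)[C@@H](Cl)CC=C | intermediate
11 | (3S)-3-chloro-N-(diisobutylalumanyl)-2,2-dimethylhex-5-en-1-imine | CC(C)C[Al](CC(C)C)N=CC(C)(C)[C@@H](Cl)CC=C | intermediate
12 | (3S)-3-chloro-2,2-dimethylhex-5-enal | O=CC(C)(C)[C@@H](Cl)CC=C | intermediate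
13 | (3S)-3-chloro-2,2-dimethylhex-5-enoic acid | OC(=O)C(C)(C)[C@@H](Cl)CC=C | intermediate
14 | methyl glycolate | COC(=O)CO | starting material
15 | methyl 2-[(tert-butyldimethylsilyl)oxy]acetate | COC(=O)CO[Si](C)(C)C(C)(C)C | intermediate
16 | ethynyltrimethylsilane | C#C[Si](C)(C)C | starting material
17 | lithium (trimethylsilyl)acetylide | [Li]C#C[Si](C)(C)C | intermediate
18 | lithium trifluoro[(trimethylsilyl)ethynyl]borate | [Li+].F[B-](F)(F)C#C[Si](C)(C)C | intermediate
19 | 1-[(tert-butyldimethylsilyl)oxy]-4-(trimethylsilyl)but-3-yn-2-one | C[Si](C)(C)C#CC(=O)CO[Si](C)(C)C(C)(C)C | intermediate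
20 | (2R)-1-[(tert-butyldimethylsilyl)oxy]-4-(trimethylsilyl)but-3-yn-2-ol | C[Si](C)(C)C#C[C@@H](O)CO[Si](C)(C)C(C)(C)C | intermediate
21 | (2R)-1-[(tert-butyldimethylsilyl)oxy]-2-[(triethylsilyl)oxy]-4-(trimethylsilyl)but-3-yne | C[Si](C)(C)C#C[C@@H](O[Si](CC)(CC)CC)CO[Si](C)(C)C(C)(C)C | intermediate
22 | (2R)-1-[(tert-butyldimethylsilyl)oxy]-2-[(triethylsilyl)oxy]but-3-yne | C#C[C@@H](O[Si](CC)(CC)CC)CO[Si](C)(C)C(C)(C)C | intermediate
23 | tributyl{(3S)-4-[(tert-butyldimethylsilyl)oxy]-3-[(triethylsilyl)oxy]but-1-en-2-yl}stannane | C=C([Sn](CCCC)(CCCC)CCCC)[C@@H](O[Si](CC)(CC)CC)CO[Si](C)(C)C(C)(C)C | intermediate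
24 | (3S)-3-chloro-2,2-dimethylhex-5-enoyl chloride | ClC(=O)C(C)(C)[C@@H](Cl)CC=C | intermediate
25 | (2R,6S)-1-[(tert-butyldimethylsilyl)oxy]-6-chloro-5,5-dimethyl-3-methylidene-2-[(triethylsilyl)oxy]non-8-en-4-one | CC(C)([C@@H](Cl)CC=C)C(=O)C(=C)[C@@H](O[Si](CC)(CC)CC)CO[Si](C)(C)C(C)(C)C | intermediate
26 | (5S)-2-{(1R)-2-[(tert-butyldimethylsilyl)oxy]-1-[(triethylsilyl)oxy]ethyl}-5-chloro-6,6-dimethylcyclohex-2-en-1-one | CC1(C)[C@@H](Cl)CC=C([C@@H](O[Si](CC)(CC)CC)CO[Si](C)(C)C(C)(C)C)C1=O | intermediate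
27 | (1R,5S)-2-{(1R)-2-[(tert-butyldimethylsilyl)oxy]-1-[(triethylsilyl)oxy]ethyl}-5-chloro-6,6-dimethylcyclohex-2-en-1-ol | CC1(C)[C@@H](Cl)CC=C([C@@H](O[Si](CC)(CC)CC)CO[Si](C)(C)C(C)(C)C)[C@H]1O | intermediate
28 | (1R,5S)-2-{(1R)-2-[(tert-butyldimethylsilyl)oxy]-1-hydroxyethyl}-5-chloro-6,6-dimethylcyclohex-2-en-1-ol | CC1(C)[C@@H](Cl)CC=C([C@@H](O)CO[Si](C)(C)C(C)(C)C)[C@H]1O | intermediate
29 | (1S,5S)-2-{(1S)-2-[(tert-butyldimethylsilyl)oxy]-1-chloroethyl}-5-chloro-6,6-dimethylcyclohex-2-en-1-ol | CC1(C)[C@@H](Cl)CC=C([C@H](Cl)CO[Si](C)(C)C(C)(C)C)[C@H]1O | intermediate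
30 | (4S,6R)-6-bromo-1-[(1S)-2-bromo-1-chloroethyl]-4-chloro-5,5-dimethylcyclohex-1-ene | CC1(C)[C@@H](Cl)CC=C([C@H](Cl)CBr)[C@@H]1Br | target

**Totals**
Total step count: 18.
Longest linear sequence: 12 steps (steps 1–6 then 13–18; the branch 7–12 then 13–18 is equally long).

**Three steps most likely to fail**

Step 4 (vinylation of the β-chloro triflate). The risk is E2 loss of triflic acid to a vinyl chloride or sluggish SN2 beside the bulky CHCl–CMe2 unit. The fallback sets out from 8 and comes back at 10. Chlorohydrin 8 is closed with K2CO3 in MeOH, with inversion at the chlorinated carbon, to (S)-2-methyl-2-(oxiran-2-yl)propanenitrile F1. CuI-catalysed CH2=CHMgBr then opens the unhindered oxirane CH2 to give (R)-3-hydroxy-2,2-dimethylhex-5-enenitrile F2. Deoxychlorination of F2 with inversion (PPh3, CCl4, 70 °C) returns 10; the two inversions give the same configuration as the direct route. The last of these steps is itself an SN2 at a neopentylic carbinol and would need forcing.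

Step 13 (Stille acylation of two hindered partners). The risk is slow tin-to-palladium transfer of the α-substituted alkenyl group and decarbonylation of the tertiary acyl palladium. The fallback sets out from 23 (with aldehyde 12 from the main route) and comes back at 25. Stannane 23 is treated with I2 in CH2Cl2 at 0 °C to give tert-butyl{[(2S)-3-iodo-2-[(triethylsilyl)oxy]but-3-en-1-yl]oxy}dimethylsilane F3. A Nozaki–Hiyama–Kishi coupling of F3 with aldehyde 12 (CrCl2, NiCl2 cat., DMSO, rt) gives (2R,4RS,6S)-1-[(tert-butyldimethylsilyl)oxy]-6-chloro-5,5-dimethyl-3-methylidene-2-[(triethylsilyl)oxy]non-8-en-4-ol F4 as a mixture of carbinol epimers. Dess–Martin oxidation of F4 removes that centre and returns dienone 25.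

Step 18 (one-pot double bromination). The risks are slow conversion of the silyl ether, SN2′ or retention at the hindered allylic carbinol, and bromide exchange at the allylic chloride during a long reaction. The fallback sets out from 29 and comes back at 30. The TBS ether of 29 is removed with HF·pyridine in THF/pyridine at 0 °C to give (1S,5S)-5-chloro-2-[(1S)-1-chloro-2-hydroxyethyl]-6,6-dimethylcyclohex-2-en-1-ol F5. A short Appel bromination of F5 (CBr4, PPh3, 2.5 equiv each, CH2Cl2, 0 °C) converts the primary alcohol quickly and the ring allylic alcohol with inversion, giving 30 with minimal exposure of the allylic chloride to bromide.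

**Further compounds**
F1 | step 4 | (S)-2-methyl-2-(oxiran-2-yl)propanenitrile | N#CC(C)(C)[C@H]1CO1
F2 | step 4 | (R)-3-hydroxy-2,2-dimethylhex-5-enenitrile | N#CC(C)(C)[C@H](O)CC=C
F3 | step 13 | tert-butyl{[(2S)-3-iodo-2-[(triethylsilyl)oxy]but-3-en-1-yl]oxy}dimethylsilane | C=C(I)[C@@H](O[Si](CC)(CC)CC)CO[Si](C)(C)C(C)(C)C
F4 | step 13 | (2R,4RS,6S)-1-[(tert-butyldimethylsilyl)oxy]-6-chloro-5,5-dimethyl-3-methylidene-2-[(triethylsilyl)oxy]non-8-en-4-ol | CC(C)([C@@H](Cl)CC=C)C(O)C(=C)[C@@H](O[Si](CC)(CC)CC)CO[Si](C)(C)C(C)(C)C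
F5 | step 18 | (1S,5S)-5-chloro-2-[(1S)-1-chloro-2-hydroxyethyl]-6,6-dimethylcyclohex-2-en-1-ol | CC1(C)[C@@H](Cl)CC=C([C@H](Cl)CO)[C@H]1O
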